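**Strategy.** The plan cuts two bonds at the ring B ketone stage (ring B = C5–C10; ring C = O, C8, C9, C11–C13): C10–CH3 and C9–C11. It exploits that quaternary C10 and ring-fusion C9 are the β- and α-carbons of a C8 carbonyl, and that neighbouring C5 already bears the bulky C4 gem-dimethyl arm. In one flask lithium dimethylcuprate methylates C10 of enone 12 anti to the C5 arm and the enolate so formed is alkylated at C9 by 3-(trimethylsilyl)but-3-en-2-one, giving diketone 17 with both stereocentres and no new ring. Enone 12 is a 3,4-disubstituted cyclohex-2-enone whose two arms end in silyl-protected primary alcohols (future C2 and C3 carboxyls).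

Key step: step 7

Remark: labdane-type locants are used (C1–C2 = arm on C10, C3–C4 = arm on C5, C16/C17/C20 = methyls on C13/C8/C10; α = face of the C5 arm, β = face of the C10 methyl; TBS = tert-butyldimethylsilyl), and 1, 3, 6, 14 and 18 are assumed to be purchasable.

**Step 1**
Reactants: 1 2-iodocyclohex-2-en-1-one
Product: 2 (1R)-2-iodocyclohex-2-en-1-ol
Conditions: (S)-2-methyl-CBS-oxazaborolidine (cat.), BH3·SMe2, THF, −20 °C
Reagents that add atoms: none
Why: Corey–Bakshi–Shibata reduction, in which the iodine-bearing alkenyl carbon plays the large group, so that the (S)-oxazaborolidine (the enantiomer that reduces acetophenone to the (R)-alcohol) should give the (R)-carbinol, the stereocentre from which all others descend.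

**Step 2**
Reactants: 2 (1R)-2-iodocyclohex-2-en-1-ol; 3 tert-butyldimethyl(vinyloxy)silane
Product: 5 (1R)-2-[2-(TBS-oxy)ethyl]cyclohex-2-en-1-ol, via alkylborane 4 (not isolated)
Conditions: 3, 9-BBN, THF, 0 °C → rt; then 2, PdCl2(dppf) (cat.), AsPh3, Cs2CO3, DMF/H2O, rt
Reagents that add atoms: tert-butyldimethyl(vinyloxy)silane C=CO[Si](C)(C)C(C)(C)C
Why: B-alkyl Suzuki–Miyaura coupling, in which 9-BBN adds to the enol ether with boron on the terminal carbon and the primary alkyl group is then transferred to the alkenyl iodide with the double bond and the carbinol centre unchanged, so the C1–C2 arm arrives already protected and no β-oxygenated organolithium reagent is needed.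

**Step 3**
Reactants: 5 (1R)-2-[2-(TBS-oxy)ethyl]cyclohex-2-en-1-ol; 6 2-methylpropanoyl chloride
Product: 7 (1R)-2-[2-(TBS-oxy)ethyl]cyclohex-2-en-1-yl 2-methylpropanoate
Conditions: pyridine, DMAP (cat.), CH2Cl2, 0 °C → rt
Reagents that add atoms: 2-methylpropanoyl chloride CC(C)C(=O)Cl
Why: Acylation of the secondary allylic alcohol under nucleophilic catalysis, which does not touch the C–O stereocentre.

**Step 4**
Reactants: 7 (1R)-2-[2-(TBS-oxy)ethyl]cyclohex-2-en-1-yl 2-methylpropanoate
Product: 10 2-[(1S)-2-[2-(TBS-oxy)ethyl]cyclohex-2-en-1-yl]-2-methylpropan-1-ol, via silyl ketene acetal 8 (not isolated), via trimethylsilyl ester 9 (not isolated)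
Conditions: LiN(iPr)2, THF, −78 °C; Me3SiCl, Et3N, −78 → 60 °C; then LiAlH4, 0 °C → rt
Reagents that add atoms: none
Why: Ireland–Claisen rearrangement with reduction in the same flask: the tetrasubstituted ketene acetal (no enolate geometry to control) undergoes a suprafacial [3,3] shift that forms C5–C4 on the ring face from which the C9–O bond departs, so the carbinol configuration is transferred to C5 (5S), the alkene moves to C9=C10, and LiAlH4 then reduces the silyl ester to the neopentyl alcohol.

**Step 5**
Reactants: 10 2-[(1S)-2-[2-(TBS-oxy)ethyl]cyclohex-2-en-1-yl]-2-methylpropan-1-ol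
Product: 11 (6S)-1-[2-(TBS-oxy)ethyl]-6-[1-(TBS-oxy)-2-methylpropan-2-yl]cyclohex-1-ene
Conditions: TBSCl, imidazole, DMF, rt
Reagents that add atoms: tert-butyldimethylsilyl chloride CC(C)(C)[Si](C)(C)Cl
Why: Silylation of the primary neopentyl alcohol, after which C2 and C3 are both masked as base- and hydride-stable silyl ethers that offer no electrophile to the enolate of step 7.

**Step 6**
Reactants: 11 (6S)-1-[2-(TBS-oxy)ethyl]-6-[1-(TBS-oxy)-2-methylpropan-2-yl]cyclohex-1-ene
Product: 12 (4S)-3-[2-(TBS-oxy)ethyl]-4-[1-(TBS-oxy)-2-methylpropan-2-yl]cyclohex-2-en-1-one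
Conditions: CrO3, 3,5-dimethylpyrazole, CH2Cl2, −20 °C
Reagents that add atoms: chromium trioxide O=[Cr](=O)=O
Why: Allylic oxidation with the CrO3–3,5-dimethylpyrazole complex, which converts a 1-alkylcyclohexene into the 3-alkylcyclohex-2-enone by attack at the ring CH2 next to the CH terminus of the alkene (here C8, as in the 7-oxidation of Δ5-steroids), the other allylic sites being the hindered C5–H beside quaternary C4 and the exocyclic C1 methylene, and which leaves the C5 stereocentre untouched.

**Step 7**
Reactants: 12 (4S)-3-[2-(TBS-oxy)ethyl]-4-[1-(TBS-oxy)-2-methylpropan-2-yl]cyclohex-2-en-1-one; 13 lithium dimethylcuprate; 14 3-(trimethylsilyl)but-3-en-2-one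
Product: 17 (2R,3S,4S)-3-[2-(TBS-oxy)ethyl]-4-[1-(TBS-oxy)-2-methylpropan-2-yl]-3-methyl-2-(3-oxobutyl)cyclohexan-1-one, via lithium enolate 15 (not isolated), via α-silyl diketone 16 (not isolated)
Conditions: 13 (from CuI, 2 MeLi), Et2O, −20 → 0 °C; then 14, THF, −78 → −20 °C; then KF, AcOH, MeOH, −78 → 0 °C
Reagents that add atoms: lithium dimethylcuprate [Li+].C[Cu-]C; 3-(trimethylsilyl)but-3-en-2-one CC(=O)C(=C)[Si](C)(C)C
Why: The cuprate complexes the enone and, through a trivalent copper β-adduct, transfers methyl to C10, leaving the regiodefined C8–C9 lithium enolate 15, which adds in Michael fashion to the α-silyl enone; silicon stabilises the new enolate, which holds back proton exchange and a second alkylation, and buffered fluoride then removes the silyl group from 16 without base. The closest known reaction type is cuprate conjugate addition with enolate trapping by an α-silyl vinyl ketone, the first half of a Robinson-type annulation; the bonds C10–C20 and C9–C11 are made and no ring is closed. C10 is set by 1,2-induction from C5: allylic strain with the C10 arm holds the C5 substituent pseudoaxial and methyl enters axially on the opposite (β) face, so CH3 ends trans to the C5 arm and the CH2CH2OTBS arm cis to it. C9 is set by C10 and C5 together: the α-face of the enolate carries both the C10 arm (axial in the reactive half-chair) and the C5 substituent, so the acceptor adds axially from the β-face, cis to the new methyl. The step needs 1,4- over 1,2-addition (given by the soft cuprate), C- over O-alkylation and no equilibration at C9, which the low temperature, the lithium counter-ion and the acidic quench should secure.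

**Step 8**
Reactants: 17 (2R,3S,4S)-diketone; 18 triethyl phosphonoacetate
Product: 19 ethyl (2E)-5-[(1R,2S,3S)-2-[2-(TBS-oxy)ethyl]-3-[1-(TBS-oxy)-2-methylpropan-2-yl]-2-methyl-6-oxocyclohexyl]-3-methylpent-2-enoate
Conditions: NaH, THF, 0 °C → rt
Reagents that add atoms: triethyl phosphonoacetate CCOC(=O)CP(=O)(OCC)OCC
Why: Horner–Wadsworth–Emmons olefination, which should occur only at the unhindered C13 methyl ketone (the C8 ketone is flanked by C9 and quaternary C10) and give mainly the (E)-enoate, the stabilised phosphonate anion being too weak a base to enolise C9 and the minor (Z)-isomer being removable by chromatography.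

**Step 9**
Reactants: 19 (E)-keto enoate
Product: 20 ethyl (2E)-5-[(1S,2R,3S)-2-[2-(TBS-oxy)ethyl]-3-[1-(TBS-oxy)-2-methylpropan-2-yl]-2-methyl-6-methylidenecyclohexyl]-3-methylpent-2-enoate (same spatial arrangement as 19)
Conditions: Zn, CH2Br2, TiCl4, THF/CH2Cl2, 0 °C → rt
Reagents that add atoms: dibromomethane BrCBr
Why: Takai–Lombardo methylenation, a non-basic gem-dimetallic reagent that converts hindered, epimerisable ketones into methylene compounds without touching esters, silyl ethers or the C9 centre.

**Step 10**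
Reactants: 20 C8-methylene enoate
Product: 21 8α,17-epoxide of 20 (spiro-oxirane at C8, oxygen α; 5S,8R,9R,10S)
Conditions: mCPBA, NaHCO3, CH2Cl2, 0 °C
Reagents that add atoms: 3-chloroperoxybenzoic acid OOC(=O)c1cccc(Cl)c1
Why: Prilezhaev epoxidation of the electron-rich 1,1-disubstituted alkene beside the inert enoate, in which oxygen should arrive from the α-face because the β-face is screened in either chair of ring B (by the axial C9 chain in one, by the axial C20 methyl in the other) whereas the α-face is open in the chair with the C10 arm equatorial, as in labd-8(17)-enes, which sets C8 with O α and CH2 β.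

**Step 11**
Reactants: 21 8α,17-epoxy enoate
Product: 22 (5S,8R,9R,10S,13E)-8α,15-diol (tertiary C8 alcohol with C17 methyl β; (E)-allylic alcohol at C13=C14–C15)
Conditions: LiAlH4, THF, 0 → 50 °C
Reagents that add atoms: none
Why: Hydride opens the spiro-oxirane by SN2 attack at its CH2 carbon, which leaves the tertiary 8α-alcohol with C17 as methyl and the C8 configuration retained, and in the same operation reduces the enoate 1,2 to the (E)-allylic alcohol.

**Step 12**
Reactants: 22 (E)-allylic alcohol diol
Product: 23 (13S,14S)-13,14-epoxide of 22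
Conditions: Ti(OiPr)4 (cat.), L-(+)-diethyl tartrate (cat.), t-BuOOH, 4 Å molecular sieves, CH2Cl2, −20 °C
Reagents that add atoms: tert-butyl hydroperoxide CC(C)(C)OO
Why: Sharpless asymmetric epoxidation of an (E)-3-methylalk-2-en-1-ol of the geraniol type, where the L-(+)-tartrate complex delivers oxygen to the face that gives the (13S,14S)-epoxy alcohol under reagent control, the remote ring stereocentres having no say.

**Step 13**
Reactants: 23 (13S,14S)-epoxy alcohol
Product: 24 (1S)-1-[(2R,4aR,5S,6S,8aR)-5-[2-(TBS-oxy)ethyl]-6-[1-(TBS-oxy)-2-methylpropan-2-yl]-2,5,8a-trimethyloctahydro-2H-chromen-2-yl]ethane-1,2-diol (ring C closed; 13R,14S)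
Conditions: camphorsulfonic acid (cat.), CH2Cl2, 0 °C → rt
Reagents that add atoms: none
Why: Acid-catalysed intramolecular epoxide opening, 6-exo and at the tertiary carbon (Markovnikov and Baldwin preferences coincide), in which the C8 hydroxyl displaces the epoxide oxygen at C13 with inversion, closing ring C and turning 13S into 13R with C16 axial and the diol side chain equatorial.

**Step 14**
Reactants: 24 ring C diol
Product: 25 (2R,4aR,5S,6S,8aR)-5-[2-(TBS-oxy)ethyl]-6-[1-(TBS-oxy)-2-methylpropan-2-yl]-2-ethenyl-2,5,8a-trimethyloctahydro-2H-chromene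
Conditions: PPh3, I2, imidazole, toluene, 90 °C
Reagents that add atoms: none
Why: Garegg–Samuelsson deoxygenation of a terminal vicinal diol, in which the primary hydroxyl becomes the iodide and the secondary alkoxyphosphonium ion then undergoes iodide-induced anti-elimination to the vinyl group, removing the C14 stereocentre and leaving quaternary C13 untouched.

**Step 15**
Reactants: 25 bis-silyl ether
Product: 26 2-[(2R,4aR,5S,6S,8aR)-2-ethenyl-5-(2-hydroxyethyl)-2,5,8a-trimethyloctahydro-2H-chromen-6-yl]-2-methylpropan-1-ol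
Conditions: Bu4NF, THF, rt → 40 °C
Reagents that add atoms: none
Why: Fluoride cleavage of both primary silyl ethers under non-acidic conditions that the tertiary allylic ether tolerates.

**Step 16**
Reactants: 26 diol
Product: 27 2-[(2R,4aR,5S,6S,8aR)-5-(carboxymethyl)-2-ethenyl-2,5,8a-trimethyloctahydro-2H-chromen-6-yl]-2-methylpropanoic acid (target; 5S,8R,9R,10S,13R)
Conditions: TEMPO (cat.), NaClO2, NaOCl (cat.), MeCN/phosphate buffer (pH 6.7), 35 °C; citric acid work-up
Reagents that add atoms: sodium chlorite [Na+].[O-]Cl=O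
Why: Oxoammonium-mediated oxidation of both primary alcohols to aldehydes, which chlorite takes on to the carboxylic acids in the same pot at near-neutral pH, conditions that should spare the vinyl group and the acid-sensitive tertiary allylic ether and that create no stereocentre.

**Compound list**

1 | 2-iodocyclohex-2-en-1-one | O=C1C(I)=CCCC1 | starting material
2 | (1R)-2-iodocyclohex-2-en-1-ol | O[C@H]1C(I)=CCCC1 | intermediate
3 | tert-butyldimethyl(vinyloxy)silane | C=CO[Si](C)(C)C(C)(C)C | starting material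
4 | 9-[2-(TBS-oxy)ethyl]-9-borabicyclo[3.3.1]nonane | CC(C)(C)[Si](C)(C)OCCB1C2CCCC1CCC2 | intermediate (not isolated)
5 | (1R)-2-[2-(TBS-oxy)ethyl]cyclohex-2-en-1-ol | O[C@H]1C(CCO[Si](C)(C)C(C)(C)C)=CCCC1 | intermediate
6 | 2-methylpropanoyl chloride | CC(C)C(=O)Cl | starting material
7 | (1R)-2-[2-(TBS-oxy)ethyl]cyclohex-2-en-1-yl 2-methylpropanoate | CC(C)C(=O)O[C@H]1C(CCO[Si](C)(C)C(C)(C)C)=CCCC1 | intermediate
8 | O-trimethylsilyl ketene acetal of 7 (1R) | CC(C)=C(O[Si](C)(C)C)O[C@H]1C(CCO[Si](C)(C)C(C)(C)C)=CCCC1 | intermediate (not isolated)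
9 | trimethylsilyl 2-[(1S)-2-[2-(TBS-oxy)ethyl]cyclohex-2-en-1-yl]-2-methylpropanoate | C[Si](C)(C)OC(=O)C(C)(C)[C@H]1CCCC=C1CCO[Si](C)(C)C(C)(C)C | intermediate (not isolated)
10 | 2-[(1S)-2-[2-(TBS-oxy)ethyl]cyclohex-2-en-1-yl]-2-methylpropan-1-ol | OCC(C)(C)[C@H]1CCCC=C1CCO[Si](C)(C)C(C)(C)C | intermediate
11 | (6S)-1-[2-(TBS-oxy)ethyl]-6-[1-(TBS-oxy)-2-methylpropan-2-yl]cyclohex-1-ene | CC(C)(C)[Si](C)(C)OCC(C)(C)[C@H]1CCCC=C1CCO[Si](C)(C)C(C)(C)C | intermediate
12 | (4S)-3-[2-(TBS-oxy)ethyl]-4-[1-(TBS-oxy)-2-methylpropan-2-yl]cyclohex-2-en-1-one (key-step precursor) | O=C1C=C(CCO[Si](C)(C)C(C)(C)C)[C@@H](C(C)(C)CO[Si](C)(C)C(C)(C)C)CC1 | intermediate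
13 | lithium dimethylcuprate (made in the flask from CuI and MeLi) | [Li+].C[Cu-]C | starting material
14 | 3-(trimethylsilyl)but-3-en-2-one | CC(=O)C(=C)[Si](C)(C)C | starting material
15 | lithium C8–C9 enolate after methyl transfer (5S,10S) | [Li+].[O-]C1=C[C@@](C)(CCO[Si](C)(C)C(C)(C)C)[C@@H](C(C)(C)CO[Si](C)(C)C(C)(C)C)CC1 | intermediate (not isolated)
16 | α-silyl diketone, C12 epimers (5S,9R,10S) | O=C1[C@H](CC(C(C)=O)[Si](C)(C)C)[C@@](C)(CCO[Si](C)(C)C(C)(C)C)[C@@H](C(C)(C)CO[Si](C)(C)C(C)(C)C)CC1 | intermediate (not isolated)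
17 | (2R,3S,4S)-3-[2-(TBS-oxy)ethyl]-4-[1-(TBS-oxy)-2-methylpropan-2-yl]-3-methyl-2-(3-oxobutyl)cyclohexan-1-one (key-step product) | O=C1[C@H](CCC(C)=O)[C@@](C)(CCO[Si](C)(C)C(C)(C)C)[C@@H](C(C)(C)CO[Si](C)(C)C(C)(C)C)CC1 | intermediate
18 | triethyl phosphonoacetate | CCOC(=O)CP(=O)(OCC)OCC | starting material
19 | ethyl (2E)-5-[(1R,2S,3S)-2-[2-(TBS-oxy)ethyl]-3-[1-(TBS-oxy)-2-methylpropan-2-yl]-2-methyl-6-oxocyclohexyl]-3-methylpent-2-enoate | CCOC(=O)/C=C(\C)CC[C@@H]1[C@@](C)(CCO[Si](C)(C)C(C)(C)C)[C@@H](C(C)(C)CO[Si](C)(C)C(C)(C)C)CCC1=O | intermediate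
20 | C8-methylene analogue of 19 (CIP 5S,9S,10R; same spatial arrangement) | CCOC(=O)/C=C(\C)CC[C@@H]1[C@@](C)(CCO[Si](C)(C)C(C)(C)C)[C@@H](C(C)(C)CO[Si](C)(C)C(C)(C)C)CCC1=C | intermediate
21 | 8α,17-epoxide of 20 (5S,8R,9R,10S) | CCOC(=O)/C=C(\C)CC[C@@H]1[C@@](C)(CCO[Si](C)(C)C(C)(C)C)[C@@H](C(C)(C)CO[Si](C)(C)C(C)(C)C)CC[C@]12CO2 | intermediate
22 | (5S,8R,9R,10S,13E)-8α,15-diol | OC/C=C(\C)CC[C@@H]1[C@@](C)(CCO[Si](C)(C)C(C)(C)C)[C@@H](C(C)(C)CO[Si](C)(C)C(C)(C)C)CC[C@@]1(C)O | intermediate
23 | (13S,14S)-13,14-epoxide of 22 | OC[C@@H]1O[C@@]1(C)CC[C@@H]2[C@@](C)(CCO[Si](C)(C)C(C)(C)C)[C@@H](C(C)(C)CO[Si](C)(C)C(C)(C)C)CC[C@@]2(C)O | intermediate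
24 | ring C tetrahydropyran 14,15-diol (5S,8R,9R,10S,13R,14S) | OC[C@H](O)[C@@]1(C)CC[C@@H]2[C@@](C)(CCO[Si](C)(C)C(C)(C)C)[C@@H](C(C)(C)CO[Si](C)(C)C(C)(C)C)CC[C@@]2(C)O1 | intermediate
25 | bis-TBS ether of the vinyl tetrahydropyran (5S,8R,9R,10S,13R) | C=C[C@@]1(C)CC[C@@H]2[C@@](C)(CCO[Si](C)(C)C(C)(C)C)[C@@H](C(C)(C)CO[Si](C)(C)C(C)(C)C)CC[C@@]2(C)O1 | intermediate
26 | C2,C3-diol (5S,8R,9R,10S,13R) | C=C[C@@]1(C)CC[C@@H]2[C@@](C)(CCO)[C@@H](C(C)(C)CO)CC[C@@]2(C)O1 | intermediate
27 | 2-[(2R,4aR,5S,6S,8aR)-5-(carboxymethyl)-2-ethenyl-2,5,8a-trimethyloctahydro-2H-chromen-6-yl]-2-methylpropanoic acid | C=C[C@@]1(C)CC[C@@H]2[C@@](C)(CC(=O)O)[C@@H](C(C)(C)C(=O)O)CC[C@@]2(C)O1 | target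

**Totals.** Total step count: 16. Longest linear sequence: 16 steps (1 → 27; the route is fully linear).

**Steps most likely to fail and their fallbacks**

- **Step 7.** Conjugate addition at the doubly hindered β-carbon may be slower than decay of the cuprate, the enolate may exchange protons with the adduct, or residual cuprate may consume the acceptor, so the coupling stalls at the methylated ketone or loses facial control at C9. Fallback: from 12 the cuprate addition would be run with Me3SiCl so that the enolate is caught at once as the trimethylsilyl enol ether F1, which is isolated. A Lewis-acid-mediated Mukaiyama–Michael addition of F1 to but-3-en-2-one (TiCl4/Ti(OiPr)4, CH2Cl2, −78 °C) would then form the same C9–C11 bond without base and with the same facial bias, returning to the route at 17.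

- **Step 6.** Hydrogen abstraction may not discriminate well enough between C8, the exocyclic C1 methylene and C5–H, or the enone may be over-oxidised. Fallback: from 11, epoxidation of the trisubstituted alkene (mCPBA) would give the epoxide F2. Phenylselenolate ((PhSe)2, NaBH4, EtOH) would open it at the secondary C9 to the hydroxy selenide F3. Oxidation (H2O2) with selenoxide syn-elimination, possible only towards C8 because C10 bears no hydrogen, would give the tertiary allylic alcohol F4. Oxidative 1,3-transposition with C5H5NH[CrO3Cl] returns to the route at 12.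

- **Step 10.** The epoxidation may show poor facial selectivity, or the β sense, because both chairs of ring B can be populated. Fallback: the stereochemically complementary construction from 19. Chemoselective addition of MeCeCl2 (MeLi, CeCl3, THF, −78 °C) to the C8 ketone places the methyl group, instead of the oxygen, on the accessible face and would give the hydroxy enoate F5 when that face is β. Reduction of the ester with iBu2AlH then returns to the route at 22, and steps 9 to 11 are not needed.

**Further compounds**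

F1 | step 7 | trimethylsilyl enol ether of the C10-methylated ketone (5S,10S) | C[Si](C)(C)OC1=C[C@@](C)(CCO[Si](C)(C)C(C)(C)C)[C@@H](C(C)(C)CO[Si](C)(C)C(C)(C)C)CC1
F2 | step 6 | 9,10-epoxide of 11 (5R; epoxide diastereomers) | CC(C)(C)[Si](C)(C)OCC(C)(C)[C@H]1CCCC2OC12CCO[Si](C)(C)C(C)(C)C
F3 | step 6 | 10-hydroxy-9-phenylselanyl derivative of 11 (5R) | CC(C)(C)[Si](C)(C)OCC(C)(C)[C@H]1CCCC([Se]c2ccccc2)C1(O)CCO[Si](C)(C)C(C)(C)C
F4 | step 6 | tertiary allylic alcohol, C10–OH with C8=C9 (5R) | CC(C)(C)[Si](C)(C)OCC(C)(C)[C@H]1CCC=CC1(O)CCO[Si](C)(C)C(C)(C)C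
F5 | step 10 | ethyl (E)-enoate bearing the tertiary 8α-hydroxy-8β-methyl group (5S,8R,9R,10S) | CCOC(=O)/C=C(\C)CC[C@@H]1[C@@](C)(CCO[Si](C)(C)C(C)(C)C)[C@@H](C(C)(C)CO[Si](C)(C)C(C)(C)C)CC[C@@]1(C)O
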